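Late in the red run target is falling: it reads 34 % at 30.0 h, less than the 41 % at 6.00 h. Can that ground be won back, and by which move?

| flask | substrate | reagent | capture agent | temperature | remark | time |
|---|---|---|---|---|---|---|
| red | 0.30 M | 0.315 M | 0.090 M | 60 °C | the very flask that is asked about, followed so far |  |
| ochre | 0.30 M | 0.63 M | 0.090 M | 66 °C | run made earlier |  |
| flask | 0.30 M | 0.315 M | 0.0900 M | 60 °C |  | 30 h |

red run (percent of the substrate charged)

| time / h | target / % |
|---|---|
| 2.50 | 34 |
| 4.00 | 40 |
| 6.00 | 41 |
| 8.00 | 39 |
| 12.0 | 39 |
| 20.0 | 37 |
| 30.0 | 34 |

ochre run (percent of the substrate charged)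

| time / min | target / % |
|---|---|
| 12.0 | 15 |
| 25.0 | 30 |
| 40.0 | 40 |
| 50.0 | 45 |
| 60.0 | 49 |
| 80.0 | 51 |
| 90.0 | 54 |

(scatter of a reading: 1.5 percentage points)

- additions bring no volume worth counting
- the numbers in the tables scatter with a standard deviation of 1.5 percentage points
- a reading or a percentage of target counts all its forms, free or not

- larch: change nothing and wait 10 h more
- elm: at 30 h take out 90 % of the released group then present, then wait 10 h
- oak: at 30 h raise the temperature by 15 K, then wait 10 h
- cedar: at 30 h add reagent, 100 % of the amount charged, then wait 10 h

- target, in percent of the substrate first charged, at 30 h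
- what to do for the largest gain in target; "none" if nothing gains more than 2 percentage points (larch / elm / oak / cedar / none)
- target present, in percent of the substrate first charged, after oak
- target present, in percent of the substrate first charged, after cedar

**Q. What does the capture agent cost?**
A. I assume that each capture agent removes one substrate's worth, so 70.0 % of the substrate stays open to target. The ochre reading of 54 % lies under this ceiling.

**Q. How do you place a run against that ceiling?**
A. In powers of ten. The split is log10 of target over the room between target and ceiling, −0.0248 for the red run at 30.0 h, so target and room are about even. The red reading at 6.00 h gives 0.150, and the last ochre reading gives 0.528, which is higher.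

**Q. What does heat do to the split?**
A. If the split is a matter of equilibrium, thermodynamic control, heat moves it. The ochre run is hotter by 6.00 K and stands 0.378 higher. Oak raises the flask by 15 K, so I take the last ochre split as my mark for oak: from the red reading at 30.0 h that is a shift of 0.553, which puts oak at 54.0 %.

**Q. But the ochre run also had twice the reagent.**
A. Yes, and these two runs can't separate the two changes. If reagent earned 0.5 of the shift, oak gives 44.9 %. I commit to that range, so oak is my choice.

**Q. And the other moves?**
A. For now I keep the reading, 34 % with its scatter of 1.5 percentage points. The red readings stop rising by 6.00 h, so I assume that the substrate has mostly reacted by 30 h and put cedar near that reading; these runs don't test that assumption, and if it fails, cedar gains. The ochre run has more target, and so presumably more released group, at a higher split, so I expect nothing from elm. Larch continues the slide.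

The forecast gives 34.5 % now, cedar as the best move, 33 % after oak and 42 % after cedar, holding that “this is a fast equilibrium”.

    substrate + reagent → open intermediate + released group (k = 0.0580 M⁻¹ min⁻¹, Ea = 85.0 kJ mol⁻¹)
    open intermediate + capture agent → trapped intermediate (k = 0.0660 M⁻¹ min⁻¹, Ea = 76.0 kJ mol⁻¹)
    open intermediate ⇌ isomer of the product (K = 5.90, k = 0.0110 min⁻¹, Ea = 97.0 kJ mol⁻¹, ΔH = −79.0 kJ mol⁻¹)
    crystals ⇌ target, rate k4*(cs4 - [target]) while solid is left; crystals form when [target] > cs4 (solubility = 0.100 M, k = 0.510 min⁻¹)
    open intermediate ⇌ target (K = 5.60, k = 0.0240 min⁻¹, Ea = 107 kJ mol⁻¹, ΔH = −1.00 kJ mol⁻¹)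
    (constants at 60 °C)

The flask gives 32.7 % at 30 h; the best move is oak, with 21 points gained, reaching 53.6 %, while cedar ends at 32.1 %. The step to the isomer of the product carries −79.0 kJ mol⁻¹, and the step to target carries −1.00 kJ mol⁻¹. After oak the split of this flask is 0.516, a shift of 0.540 from the reading, above 0.277 and below 0.553. The same flask left untouched reads 31.4 % at 5.0 d, a split of −0.0907.

All runs stem from a simulated flask with constants of no real substance, and the scatter is random.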